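**Retrosynthetic overview**

- Ring B is a 2-acylorcinol: the ketone-bearing C1' lies between the oxygenated C2' (OH) and C6' (OMe), with the methyl on C4'. This is the pattern of a Claisen-folded chain, so ring B is disconnected at C1'–C6'.
- Benzyl hydrogenolysis and mono-O-methylation lead back to the 2,6-dihydroxy-4-methylbenzoyl compound 13. Compound 13 is unravelled to the 6-(aroylmethyl)-4-methyl-2-pyrone 11 (pyrone-to-acylresorcinol ring transformation).
- Compound 11 comes from the ring-A aldehyde 7 and the C6-methyl anion of 4,6-dimethyl-2-pyrone 8, by aldol addition and oxidation.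
- Compound 7 comes from methyl 5-methoxysalicylate 1 by two phenol-directed ortho-formylations. O-Methylation and a Baeyer–Villiger oxidation between them place the C3 oxygen before the C4 carbon.
- Ring order: ring A is purchased, the pyrone ring comes from 8 and is consumed, and ring B is formed last (step 8).

Key step: step 8

Assumption: the target has no stereocentre and no configurationally stable axis, so no enantiocontrol is needed; 1 and 8 are taken as purchased (1 is otherwise one Fischer esterification from 5-methoxysalicylic acid).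

**Route**

Step 1
Reactants: 1 methyl 5-methoxysalicylate (methyl 2-hydroxy-5-methoxybenzoate)
Product: 2 methyl 3-formyl-2-hydroxy-5-methoxybenzoate
Conditions: hexamethylenetetramine, TFA, 85 °C; then H2O/aq. HCl, 60 °C
Reagents that add atoms: hexamethylenetetramine C1N2CN3CN1CN(C2)C3; water O
Why: Duff formylation should go ortho to the phenol at C3, the only free position ortho to OH (para is blocked by OMe), as in the double Duff formylation of 4-methoxyphenol.

Step 2
Reactants: 2 methyl 3-formyl-2-hydroxy-5-methoxybenzoate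
Product: 3 methyl 3-formyl-2,5-dimethoxybenzoate
Conditions: MeI, K2CO3, DMF, 40 °C
Reagents that add atoms: iodomethane CI
Why: Williamson ether synthesis on the acidic, doubly carbonyl-flanked phenol fixes the C2 methoxy group before the C3 oxygen exists, so no selective alkylation of a catechol is needed.

Step 3
Reactants: 3 methyl 3-formyl-2,5-dimethoxybenzoate
Product: 5 methyl 3-hydroxy-2,5-dimethoxybenzoate, via aryl formate 4 (not isolated)
Conditions: mCPBA, CH2Cl2, rt to 40 °C; then cat. K2CO3, MeOH, rt
Reagents that add atoms: mCPBA OOC(=O)c1cccc(Cl)c1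
Why: Baeyer–Villiger (Dakin-type) oxidation of an ortho-alkoxybenzaldehyde should proceed by aryl migration to the formate, which mild methanolysis cleaves without touching the methyl ester.

Step 4
Reactants: 5 methyl 3-hydroxy-2,5-dimethoxybenzoate
Product: 6 methyl 4-formyl-3-hydroxy-2,5-dimethoxybenzoate
Conditions: MgCl2, Et3N, (CH2O)n, MeCN, reflux; aq. HCl work-up
Reagents that add atoms: paraformaldehyde (as formaldehyde) C=O
Why: The magnesium phenoxide-mediated ortho-formylation (Casnati–Skattebøl) delivers formaldehyde only ortho to the phenol, and C4 is the only free ortho carbon since C2 carries OMe; the analogous formylation of methyl 3-hydroxybenzoate para to the ester is the model.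

Step 5
Reactants: 6 methyl 4-formyl-3-hydroxy-2,5-dimethoxybenzoate
Product: 7 methyl 3-(benzyloxy)-4-formyl-2,5-dimethoxybenzoate
Conditions: BnBr, K2CO3, DMF, 50 °C
Reagents that add atoms: benzyl bromide BrCc1ccccc1
Why: Williamson benzylation masks the C3 phenol, which must stay distinct from the ring-B phenols until the end.

Step 6
Reactants: 8 4,6-dimethyl-2H-pyran-2-one; 7 methyl 3-(benzyloxy)-4-formyl-2,5-dimethoxybenzoate
Product: 10 methyl 3-(benzyloxy)-4-[1-hydroxy-2-(4-methyl-2-oxo-2H-pyran-6-yl)ethyl]-2,5-dimethoxybenzoate (racemic), via lithium dienolate 9 (not isolated)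
Conditions: 8, LiHMDS, THF, −78 °C; then 7, −78 °C; AcOH quench at −78 °C
Reagents that add atoms: none
Why: Vinylogous aldol addition: the C6-methyl group of the pyrone gives the linearly conjugated dienolate, which should add through its exocyclic carbon to the aldehyde in preference to the methyl ester at −78 °C; the carbinol centre forms as a racemate and is removed in step 7.

Step 7
Reactants: 10 methyl 3-(benzyloxy)-4-[1-hydroxy-2-(4-methyl-2-oxo-2H-pyran-6-yl)ethyl]-2,5-dimethoxybenzoate
Product: 11 methyl 3-(benzyloxy)-2,5-dimethoxy-4-[2-(4-methyl-2-oxo-2H-pyran-6-yl)acetyl]benzoate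
Conditions: Dess–Martin periodinane (1.2 equiv), NaHCO3, CH2Cl2, 0 °C to rt
Reagents that add atoms: none
Why: Dess–Martin oxidation of the secondary benzylic alcohol under buffered, non-basic conditions should give the aryl ketone without E1cB dehydration to the styrylpyrone.

Step 8
Reactants: 11 methyl 3-(benzyloxy)-2,5-dimethoxy-4-[2-(4-methyl-2-oxo-2H-pyran-6-yl)acetyl]benzoate
Product: 13 methyl 3-(benzyloxy)-4-(2,6-dihydroxy-4-methylbenzoyl)-2,5-dimethoxybenzoate, via ring-opened Z-enoate 12 (not isolated)
Conditions: Mg(OMe)2 (excess), MeOH, reflux; then cold 1 M HCl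
Reagents that add atoms: none
Why: Methoxide adds to the lactone carbonyl of the pyrone and opens it to the magnesium-chelated diketonate of the (Z)-enoate 12. The carbon between the two ketones (future C1') then attacks the methyl ester carbon (future C6') in a 6-exo-trig Claisen (Dieckmann-type) closure, and loss of methoxide followed by enolisation gives the aromatic resorcinol ring B, which makes the sequence irreversible. The closest known reaction type is the magnesium methoxide-mediated conversion of 6-(2-oxoalkyl)-2-pyrones into acylresorcinols. No stereocentre is formed. The step needs C-acylation at C1' to win over aldol closure onto the aryl ketone and over retro-Claisen cleavage of the ArCO–CH2 bond: the aryl ketone is shielded by its two ortho alkoxy groups, Mg2+ holds the diketone as a chelated enolate, and the Z geometry inherited from the pyrone keeps ester and carbanion within reach. Anhydrous methoxide only exchanges the ring-A methyl ester with itself, and the benzyl ether is inert.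

Step 9
Reactants: 13 methyl 3-(benzyloxy)-4-(2,6-dihydroxy-4-methylbenzoyl)-2,5-dimethoxybenzoate
Product: 14 methyl 3-(benzyloxy)-4-(2-hydroxy-6-methoxy-4-methylbenzoyl)-2,5-dimethoxybenzoate
Conditions: MeI (1.1 equiv), K2CO3, acetone, rt to 40 °C
Reagents that add atoms: iodomethane CI
Why: Williamson methylation of one of the two symmetry-equivalent ring-B phenols should stop at the mono-ether, because the remaining hydroxyl is locked in a hydrogen bond to the ketone, as with 2,6-dihydroxyaryl ketones in general.

Step 10
Reactants: 14 methyl 3-(benzyloxy)-4-(2-hydroxy-6-methoxy-4-methylbenzoyl)-2,5-dimethoxybenzoate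
Product: 15 Pseudocercone A (methyl 3-hydroxy-4-(2-hydroxy-6-methoxy-4-methylbenzoyl)-2,5-dimethoxybenzoate)
Conditions: H2 (1 atm), 10% Pd/C, EtOAc, rt
Reagents that add atoms: none
Why: Catalytic hydrogenolysis should cleave the benzyl ether while the hindered, chelated tetra-ortho-substituted benzophenone carbonyl resists reduction at 1 atm.

**Compound list**

1 | methyl 5-methoxysalicylate (methyl 2-hydroxy-5-methoxybenzoate) | COC(=O)c1cc(OC)ccc1O | starting material
2 | methyl 3-formyl-2-hydroxy-5-methoxybenzoate | COC(=O)c1cc(OC)cc(C=O)c1O | intermediate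
3 | methyl 3-formyl-2,5-dimethoxybenzoate | COC(=O)c1cc(OC)cc(C=O)c1OC | intermediate
4 | methyl 3-(formyloxy)-2,5-dimethoxybenzoate (aryl formate, not isolated) | COC(=O)c1cc(OC)cc(OC=O)c1OC | intermediate
5 | methyl 3-hydroxy-2,5-dimethoxybenzoate | COC(=O)c1cc(OC)cc(O)c1OC | intermediate
6 | methyl 4-formyl-3-hydroxy-2,5-dimethoxybenzoate | COC(=O)c1cc(OC)c(C=O)c(O)c1OC | intermediate
7 | methyl 3-(benzyloxy)-4-formyl-2,5-dimethoxybenzoate | COC(=O)c1cc(OC)c(C=O)c(OCc2ccccc2)c1OC | intermediate
8 | 4,6-dimethyl-2H-pyran-2-one | CC1=CC(C)=CC(=O)O1 | starting material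
9 | lithium 4-methyl-6-methylidene-6H-pyran-2-olate (C6-methyl-lithiated 8, not isolated) | C=C1C=C(C)C=C(O[Li])O1 | intermediate
10 | methyl 3-(benzyloxy)-4-[1-hydroxy-2-(4-methyl-2-oxo-2H-pyran-6-yl)ethyl]-2,5-dimethoxybenzoate (racemic) | COC(=O)c1cc(OC)c(C(O)CC2=CC(C)=CC(=O)O2)c(OCc2ccccc2)c1OC | intermediate
11 | methyl 3-(benzyloxy)-2,5-dimethoxy-4-[2-(4-methyl-2-oxo-2H-pyran-6-yl)acetyl]benzoate | COC(=O)c1cc(OC)c(C(=O)CC2=CC(C)=CC(=O)O2)c(OCc2ccccc2)c1OC | intermediate
12 | methyl (2Z)-7-[2-(benzyloxy)-3,6-dimethoxy-4-(methoxycarbonyl)phenyl]-3-methyl-5,7-dioxohept-2-enoate (not isolated) | COC(=O)/C=C(C)\CC(=O)CC(=O)c1c(OC)cc(C(=O)OC)c(OC)c1OCc1ccccc1 | intermediate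
13 | methyl 3-(benzyloxy)-4-(2,6-dihydroxy-4-methylbenzoyl)-2,5-dimethoxybenzoate | COC(=O)c1cc(OC)c(C(=O)c2c(O)cc(C)cc2O)c(OCc2ccccc2)c1OC | intermediate
14 | methyl 3-(benzyloxy)-4-(2-hydroxy-6-methoxy-4-methylbenzoyl)-2,5-dimethoxybenzoate | COC(=O)c1cc(OC)c(C(=O)c2c(O)cc(C)cc2OC)c(OCc2ccccc2)c1OC | intermediate
15 | Pseudocercone A | COC(=O)c1cc(OC)c(C(=O)c2c(O)cc(C)cc2OC)c(O)c1OC | target

**Step count**

Total steps: 10. Longest linear sequence: 10 steps (1 to 15); 8 enters at step 6.

**Steps most likely to fail**

1. Step 8 (pyrone to acylresorcinol). Three processes could intervene: methoxide could cleave the hindered ArCO–CH2 bond (retro-Claisen); the opened chain could close in the aldol mode onto the aryl ketone; or the enolate of 11 could resist lactone opening. The fallback sets out from aldehyde 7 and comes back at 13, joining a preformed ring B. Orcinol is protected with MOMCl/iPr2NEt to give 1,3-bis(methoxymethoxy)-5-methylbenzene F1. n-BuLi (THF, 0 °C) should lithiate F1 between the two acetal oxygens to give [2,6-bis(methoxymethoxy)-4-methylphenyl]lithium F2. Addition of F2 to 7 at −78 °C should give the diarylmethanol methyl 3-(benzyloxy)-4-{[2,6-bis(methoxymethoxy)-4-methylphenyl](hydroxy)methyl}-2,5-dimethoxybenzoate F3. Dess–Martin oxidation should then give the benzophenone methyl 3-(benzyloxy)-4-[2,6-bis(methoxymethoxy)-4-methylbenzoyl]-2,5-dimethoxybenzoate F4. HCl in MeOH should remove both MOM groups and return 13.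

2. Step 6 (vinylogous aldol). Deprotonation could occur in part at the C4-methyl group or on the ring; the hindered lithium aldolate could revert (retro-aldol); or it could eliminate to the styrylpyrone. The fallback sets out from 7 and comes back at 11 by working at the carboxylic oxidation level. Pinnick oxidation (NaClO2, NaH2PO4, 2-methyl-2-butene) should give 2-(benzyloxy)-3,6-dimethoxy-4-(methoxycarbonyl)benzoic acid F5. Oxalyl chloride with catalytic DMF should give methyl 3-(benzyloxy)-4-(chlorocarbonyl)-2,5-dimethoxybenzoate F6. F6 is added at −78 °C to 2.2 equivalents of dienolate 9, the second equivalent serving to deprotonate the more acidic product. C-Acylation at the exocyclic carbon should give 11 directly, with no aldolate to eliminate and no oxidation step.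

3. Step 4 (second ortho-formylation). Substitution at C4 could be slow, because the site is crowded between OH and OMe and lies para to the ester; hydroxymethyl and diarylmethane side products could then accumulate. The fallback sets out from 5 and comes back at 7, carrying the carbon in by a sigmatropic shift. O-Allylation (allyl bromide, K2CO3) should give methyl 2,5-dimethoxy-3-(prop-2-en-1-yloxy)benzoate F7. Aromatic Claisen rearrangement (N,N-diethylaniline, 190 °C) should place the allyl group on C4, the only free ortho carbon, giving methyl 3-hydroxy-2,5-dimethoxy-4-(prop-2-en-1-yl)benzoate F8. Benzylation (BnBr, K2CO3) should give methyl 3-(benzyloxy)-2,5-dimethoxy-4-(prop-2-en-1-yl)benzoate F9. Isomerisation with RuHCl(CO)(PPh3)3 (toluene, 80 °C) should give methyl 3-(benzyloxy)-2,5-dimethoxy-4-[(1E)-prop-1-en-1-yl]benzoate F10. Lemieux–Johnson cleavage (cat. OsO4, NaIO4) should return 7.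

**Further compounds**

F1 | step 8 | 1,3-bis(methoxymethoxy)-5-methylbenzene | Cc1cc(OCOC)cc(OCOC)c1
F2 | step 8 | [2,6-bis(methoxymethoxy)-4-methylphenyl]lithium | [Li]c1c(OCOC)cc(C)cc1OCOC
F3 | step 8 | methyl 3-(benzyloxy)-4-{[2,6-bis(methoxymethoxy)-4-methylphenyl](hydroxy)methyl}-2,5-dimethoxybenzoate (racemic) | COC(=O)c1cc(OC)c(C(O)c2c(OCOC)cc(C)cc2OCOC)c(OCc2ccccc2)c1OC
F4 | step 8 | methyl 3-(benzyloxy)-4-[2,6-bis(methoxymethoxy)-4-methylbenzoyl]-2,5-dimethoxybenzoate | COC(=O)c1cc(OC)c(C(=O)c2c(OCOC)cc(C)cc2OCOC)c(OCc2ccccc2)c1OC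
F5 | step 6 | 2-(benzyloxy)-3,6-dimethoxy-4-(methoxycarbonyl)benzoic acid | COC(=O)c1cc(OC)c(C(=O)O)c(OCc2ccccc2)c1OC
F6 | step 6 | methyl 3-(benzyloxy)-4-(chlorocarbonyl)-2,5-dimethoxybenzoate | COC(=O)c1cc(OC)c(C(Cl)=O)c(OCc2ccccc2)c1OC
F7 | step 4 | methyl 2,5-dimethoxy-3-(prop-2-en-1-yloxy)benzoate | COC(=O)c1cc(OC)cc(OCC=C)c1OC
F8 | step 4 | methyl 3-hydroxy-2,5-dimethoxy-4-(prop-2-en-1-yl)benzoate | COC(=O)c1cc(OC)c(CC=C)c(O)c1OC
F9 | step 4 | methyl 3-(benzyloxy)-2,5-dimethoxy-4-(prop-2-en-1-yl)benzoate | COC(=O)c1cc(OC)c(CC=C)c(OCc2ccccc2)c1OC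
F10 | step 4 | methyl 3-(benzyloxy)-2,5-dimethoxy-4-[(1E)-prop-1-en-1-yl]benzoate | COC(=O)c1cc(OC)c(/C=C/C)c(OCc2ccccc2)c1OC
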